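The numbers in the tables were computed on assumed constants, and the scatter is random.

If I divide the substrate's loss per minute by the substrate still there, what remains is a clock for the activator, and I carry that clock through these set-ups.

| setting | elm | birch | maple | ash | epsilon | alpha | beta | zeta |
|---|---|---|---|---|---|---|---|---|
| substrate | 0.050 M | 0.025 M | 0.038 M | 0.050 M | 0.050 M | 0.050 M | 0.050 M | 0.050 M |
| activator | 0.95 equiv | 0.95 equiv | 0.95 equiv | 0.95 equiv | 0.950 equiv | 0.950 equiv (fed, over 32.0 min) | 0.950 equiv | 0.950 equiv |
| protic impurity | 5 mM | 5 mM | 5 mM | 10 mM | 5.00 mM | 5.00 mM | 5.00 mM | 5.00 mM |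
| remark | run made earlier | run made earlier | run made earlier | run made earlier | a tube with plug flow, the mixed feed as stated, residence time 40 min | all but activator at the start; activator goes in evenly over 32.0 min, the run ends at 40 min | a closed flask charged with all of it at once and left for 40 min | a single well-mixed tank run continuously and read at steady state, 40 min in it on average |
| time |  |  |  |  | 40 min | 40 min | 40 min |  |

| run | time / min | ring / % | substrate / % |
|---|---|---|---|
| elm | 3.00 | 7 | 65 |
| elm | 5.00 | 9 | 56 |
| elm | 8.00 | 16 | 51 |
| elm | 15.0 | 23 | 39 |
| elm | 25.0 | 30 | 37 |
| elm | 40.0 | 33 | 32 |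
| birch | 4.00 | 6 | 77 |
| birch | 6.00 | 8 | 72 |
| birch | 10.0 | 18 | 62 |
| birch | 20.0 | 27 | 50 |
| birch | 30.0 | 30 | 44 |
| birch | 50.0 | 33 | 45 |
| maple | 4.00 | 10 | 67 |
| maple | 6.00 | 15 | 61 |
| maple | 10.0 | 22 | 51 |
| maple | 20.0 | 28 | 38 |
| maple | 30.0 | 31 | 37 |
| maple | 50.0 | 35 | 34 |
| ash | 4.00 | 12 | 64 |
| ash | 12.0 | 22 | 45 |
| ash | 20.0 | 25 | 41 |
| ash | 30.0 | 29 | 36 |
| ash | 50.0 | 29 | 31 |

(readings scatter by 1.5 percentage points)

- the stated concentrations are those of everything mixed, before any reaction; amounts are the same in each set-up
- the earlier runs were read with a standard deviation of 1.5 percentage points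
- the feed brings no volume worth counting
- the earlier runs were made in a closed, stirred flask

* the set-up with the highest amount of ring at the outlet or at the end, in percent of the substrate put in ("none" if the first two lie within 2 percentage points) (epsilon / alpha / beta / zeta / none)
* amount of ring at the outlet or at the end, in percent of the substrate put in, epsilon
* amount of ring at the outlet or at the end, in percent of the substrate put in, alpha
* amount of ring at the outlet or at the end, in percent of the substrate put in, beta
* amount of ring at the outlet or at the end, in percent of the substrate put in, zeta

Elm opens with a fractional rate of substrate loss, averaged over the first 3.00 min, of 0.144 min⁻¹; this is a mean over a falling rate and not a constant, since the activator is not in excess and goes down with the substrate. Birch opens at 0.0653 min⁻¹; elm's figure is twice birch's, as its charge is, so I take the fractional rate to follow [activator]. Between 15.0 min and 40.0 min elm reads 0.00791 min⁻¹, a slowing by a factor of 18.2. The substrate's own fall, by a factor of 3.12, is divided out of this figure. These are readings, with their scatter of 1.5 percentage points.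

The accumulated slowing means this: the 32% of substrate left in elm after 40.0 min is what the opening rate reaches in 7.94 min. I call this the full-strength minutes: the time at the opening fractional rate that gives the same loss, which I also read as the working life of the activator.

Beta repeats elm, and plug flow gives each slice of epsilon the same clock, so I expect ring near 33% in both. In alpha the last portion of activator still has 8.00 min, about 7.94 min, so I hold alpha level with beta. In zeta the activator leaves by loss over 7.94 min and by washing out over 40 min, which keeps it at 0.166 of its charge, a weak and steady clock; I put zeta's ring a little below beta's.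

The forecast gives 33.5% for epsilon, 37% for alpha, 33.5% for beta and 28% for zeta, and against my level pair it names alpha as best, since “Dosing keeps the intermediate low with similar conversion”.

The flask gives 32.1% for epsilon, 33.4% for alpha, 32.1% for beta and 31.0% for zeta, so the answer for best is none: the first two lie 1.3 points apart, inside 2 points.

    substrate + activator → activated form (k = 0.0710 M⁻¹ s⁻¹)
    activated form → ring (k = 0.00320 s⁻¹)
    substrate + activated form → open dimer (k = 0.0680 M⁻¹ s⁻¹)
    activator + protic impurity → quenched reagent (k = 1.20 M⁻¹ s⁻¹)
    2 substrate → self-condensation product A (k = 1.70 × 10⁻⁴ M⁻¹ s⁻¹)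
    2 activator → self-condensation product B (k = 0.0460 M⁻¹ s⁻¹)

In zeta the activator stands at 0.00724 M, which is 0.152 of its charge, against my 0.166. Alpha's 23.6% of substrate is worth 10.1 min, more than my reading of 7.94 min for elm, yet its ring stands just 1.3 points above beta's. The largest single effect on alpha's ring is the step from substrate and activated form to open dimer. Alpha's open dimer holds 38.0% of the substrate charged, each percent of it counted as two, and with that step taken away alpha's ring goes from 33.4% to 55.7%.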